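Everything rests on cutting ring A at C7–C8 and C4a–C5. This releases C5–C6–C7 as a symmetric methoxymalonyl unit. It leaves ring C, with O1, C2, C3, C4, C4a, C8a and the exocyclic C8–O8, as a 4-pyranone of the kojic acid type. The key step exploits the 1,3-relation of C8 and C4a across C8a: they are the gamma and alpha carbons of the extended enol of the C4 carbonyl, so both can bond to acyl carbons. One operation forms two C–C bonds, closes and aromatises ring A, and unveils the 5- and 7-hydroxyls. Its precursor is a 6-anisyl-5-methoxy-4-pyranone whose C2 side chain is a CH2 already bearing the isovalerate.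

Key step: step 7

Remark on numbering: flavone atom numbers are used in step 7. C6, C5, C4, C3, C2 and the side-chain CH2 of the pyranone become C2, C3, C4, C4a, C8a and C8 of the flavone.

Remark on the design of the key step:
- The silyl dienol ether is made first with close to one equivalent of TMSOTf, so the enolisable isovalerate is left alone.
- It is then added to the dichloride with practically no free amine present, so the dichloride is not converted to its ketene and oligomerised before C7–C8 exists.
- The amine needed for the second bond is added last.

Assumption: the exocyclic C8=C8a bond of the dienol ether equilibrates in the flask and is drawn without geometry. The enol of the dienylketene is drawn as the Z isomer, the only one that can close.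

Step 1
Reactants: 1 kojic acid (5-hydroxy-2-(hydroxymethyl)-4H-pyran-4-one)
Product: 2 6-iodokojic acid (5-hydroxy-2-(hydroxymethyl)-6-iodo-4H-pyran-4-one)
Conditions: NIS (1.05 equiv), DMF, 0 °C to rt, dark
Reagents that add atoms: N-iodosuccinimide, O=C1CCC(=O)N1I
Why: Electrophilic iodination of an enol: the free 5-OH activates only its ortho carbon C6, the site at which kojic acid is known to take up halogen, Mannich and aldol electrophiles, whereas C3 has no such donor.

Step 2
Reactants: 2 6-iodokojic acid
Product: 3 2-(hydroxymethyl)-6-iodo-5-methoxy-4H-pyran-4-one
Conditions: MeI (1.2 equiv), K2CO3 (1.2 equiv), DMF, rt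
Reagents that add atoms: iodomethane, CI
Why: Williamson ether synthesis: carbonate ionises only the acidic enolic 5-OH, so the primary alcohol stays free and no protecting group is needed.

Step 3
Reactants: 3 2-(hydroxymethyl)-6-iodo-5-methoxy-4H-pyran-4-one; 4 4-methoxyphenylboronic acid
Product: 5 2-(hydroxymethyl)-5-methoxy-6-(4-methoxyphenyl)-4H-pyran-4-one
Conditions: Pd(PPh3)4 (5 mol %), K2CO3 (2 equiv), 1,4-dioxane/H2O (4:1), 80 °C
Reagents that add atoms: 4-methoxyphenylboronic acid (4), COc1ccc(B(O)O)cc1
Why: Suzuki–Miyaura coupling: the C6–I bond, a vinylogous acyl iodide, should add quickly to zerovalent palladium, and the free alcohol, the enol ether and the pyranone carbonyl are spectators under aqueous carbonate.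

Step 4
Reactants: 5 2-(hydroxymethyl)-5-methoxy-6-(4-methoxyphenyl)-4H-pyran-4-one; 6 isovaleryl chloride (3-methylbutanoyl chloride)
Product: 7 [5-methoxy-6-(4-methoxyphenyl)-4-oxo-4H-pyran-2-yl]methyl 3-methylbutanoate
Conditions: 6 (1.1 equiv), Et3N (1.3 equiv), DMAP (cat.), CH2Cl2, 0 °C to rt
Reagents that add atoms: isovaleryl chloride (6), CC(C)CC(=O)Cl
Why: DMAP-catalysed O-acylation of the only hydroxyl group present, which fixes the isovalerate on the oxygen that becomes O8 before any phenol exists.

Step 5
Reactants: 8 dimethyl methoxymalonate
Product: 10 methoxymalonic acid, via disodium methoxymalonate 9 (not isolated)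
Conditions: NaOH (2.1 equiv), H2O/MeOH, 0 °C to rt; then 2 M HCl to pH 1 at 0 °C, NaCl saturation, EtOAc extraction, evaporation below 25 °C
Reagents that add atoms: sodium hydroxide, [Na+].[OH-]
Why: Saponification of both methyl esters followed by cold acidification of 9; working at or below room temperature keeps the malonic acid from decarboxylating.

Step 6
Reactants: 10 methoxymalonic acid
Product: 11 methoxymalonyl dichloride
Conditions: (COCl)2 (2.5 equiv), DMF (cat.), CH2Cl2, 0 °C to rt; volatiles removed below 20 °C; used at once as a CH2Cl2 solution
Reagents that add atoms: oxalyl chloride, O=C(Cl)C(=O)Cl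
Why: Acid chloride formation by way of the Vilsmeier-type chloroiminium chloride from DMF and oxalyl chloride, a method that runs below room temperature and leaves only gases, so that the base- and heat-sensitive dichloride needs no distillation.

Step 7
Reactants: 7 [5-methoxy-6-(4-methoxyphenyl)-4-oxo-4H-pyran-2-yl]methyl 3-methylbutanoate; 11 methoxymalonyl dichloride
Product: 16 5,7,8-trihydroxy-3,6,4'-trimethoxyflavone 8-isovalerate (target), via silyl dienol ether 12 (not isolated), via C8-acylated keto acid chloride 13 (not isolated), via dienylketene 14 (not isolated), via 4a-H cyclohexadienone 15 (not isolated)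
Conditions: 7, TMSOTf (1.1 equiv), Et3N (1.1 equiv), CH2Cl2, −78 to 0 °C; cannulated into 11 (1.0 equiv), CH2Cl2 (high dilution), −78 °C; then Et3N (2.5 equiv), −78 °C to rt; aq. citric acid work-up
Reagents that add atoms: methoxymalonyl dichloride (11), COC(C(=O)Cl)C(=O)Cl; trimethylsilyl triflate, C[Si](C)(C)OS(=O)(=O)C(F)(F)F (its silyl group stays only in 12)
Why: Proposed new method: silylation of the C4 carbonyl oxygen, the most Lewis-basic site of 7, acidifies the C8 methylene enough for Et3N to remove a proton, and the resulting 2-alkylidene-2H-pyran 12 attacks one acyl chloride of 11 through its exocyclic carbon C8, which forms C7–C8, expels TMSCl and restores the pyranone in 13. The late portion of Et3N takes HCl from the ClCO–CH(OMe) end and enolises the C7 ketone towards C8, which lines up the triene C4a=C8a–C8=C7–C6=C5 of dienylketene 14. Ring A closes by a thermal disrotatory six-electron electrocyclisation that forms C4a–C5 and gives dienone 15 (a polar 6-exo-trig attack of C4a of the re-enolised pyranone on the acyl carbon would make the same bond), and two proton shifts then deliver the aromatic 5,7-diol 16. The closest known reaction types are the Effenberger alpha,alpha' bis-acylation of enol ethers with malonyl dichloride, the C-acylation of methylenepyrans at the exocyclic carbon, the three-plus-three cyclocondensation of 1,3-bis(silyl enol ethers) with 1,3-dielectrophiles and the dienylketene closure of the Danheiser benzannulation, none of which has been shown on a 2-(acyloxymethyl)-4-pyranone. No stereocentre is created in 16, since C8 and C6 of 13 and C4a of 15 all end up trigonal. The step needs carbon over oxygen acylation, pyranone over ester enolisation and no orientational choice: O4 carries silicon and any O-acyl product stays an acyl donor that can revert while aromatisation cannot, the single equivalent of TMSOTf goes to the far more basic pyranone oxygen, the only enol oxygen near the acyl chloride of 13 (O7) could close nothing larger than a four-membered ring, C2 and C3 are substituted so that C4a is the one free ring carbon, and the mirror-symmetric dielectrophile places C6–OMe between the two new hydroxyls whichever end reacts first.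

Compound list
1 | kojic acid (5-hydroxy-2-(hydroxymethyl)-4H-pyran-4-one) | OCc1cc(=O)c(O)co1 | starting material
2 | 6-iodokojic acid (5-hydroxy-2-(hydroxymethyl)-6-iodo-4H-pyran-4-one) | OCc1cc(=O)c(O)c(I)o1 | intermediate
3 | 2-(hydroxymethyl)-6-iodo-5-methoxy-4H-pyran-4-one | OCc1cc(=O)c(OC)c(I)o1 | intermediate
4 | 4-methoxyphenylboronic acid | COc1ccc(B(O)O)cc1 | starting material
5 | 2-(hydroxymethyl)-5-methoxy-6-(4-methoxyphenyl)-4H-pyran-4-one | OCc1cc(=O)c(OC)c(-c2ccc(OC)cc2)o1 | intermediate
6 | isovaleryl chloride (3-methylbutanoyl chloride) | CC(C)CC(=O)Cl | starting material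
7 | [5-methoxy-6-(4-methoxyphenyl)-4-oxo-4H-pyran-2-yl]methyl 3-methylbutanoate | CC(C)CC(=O)OCc1cc(=O)c(OC)c(-c2ccc(OC)cc2)o1 | intermediate
8 | dimethyl methoxymalonate | COC(C(=O)OC)C(=O)OC | starting material
9 | disodium methoxymalonate (not isolated) | COC(C(=O)[O-])C(=O)[O-].[Na+].[Na+] | intermediate
10 | methoxymalonic acid | COC(C(=O)O)C(=O)O | intermediate
11 | methoxymalonyl dichloride | COC(C(=O)Cl)C(=O)Cl | intermediate
12 | silyl dienol ether, [5-methoxy-6-(4-methoxyphenyl)-4-(trimethylsilyloxy)-2H-pyran-2-ylidene]methyl 3-methylbutanoate, E/Z not defined (not isolated) | CC(C)CC(=O)OC=C1C=C(O[Si](C)(C)C)C(OC)=C(c2ccc(OC)cc2)O1 | intermediate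
13 | C8-acylated keto acid chloride, 4-chloro-3-methoxy-1-[5-methoxy-6-(4-methoxyphenyl)-4-oxo-4H-pyran-2-yl]-2,4-dioxobutyl 3-methylbutanoate, both centres epimerisable and undefined (not isolated) | CC(C)CC(=O)OC(C(=O)C(OC)C(=O)Cl)c1cc(=O)c(OC)c(-c2ccc(OC)cc2)o1 | intermediate
14 | dienylketene, Z enol of the C7 ketone with the C6=C5=O ketene (not isolated) | CC(C)CC(=O)O/C(c1cc(=O)c(OC)c(-c2ccc(OC)cc2)o1)=C(\O)C(OC)=C=O | intermediate
15 | 4a-H cyclohexadienone, primary electrocyclisation product, racemic at C4a (not isolated) | CC(C)CC(=O)OC1=C2OC(c3ccc(OC)cc3)=C(OC)C(=O)C2C(=O)C(OC)=C1O | intermediate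
16 | 5,7,8-trihydroxy-3,6,4'-trimethoxyflavone 8-isovalerate | COc1ccc(-c2oc3c(OC(=O)CC(C)C)c(O)c(OC)c(O)c3c(=O)c2OC)cc1 | target

Total step count: 7. Longest linear sequence: 5 steps (steps 1, 2, 3, 4 and 7). The dichloride branch (steps 5 and 6) joins at step 7.

Steps most likely to fail

Step 7. Several processes may compete with the annulation:
- amine-induced self-condensation of the dielectrophile through its ketene;
- attachment of two pyranone units to one malonyl unit;
- oxygen acylation at O4 or at the C7 enol in place of closure at C4a;
- enolisation of the isovalerate;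
- base-induced drift of the acyl group from O8 to O7. This is countered by the acidic quench, and the ester of the less acidic 8-phenol is expected to be the more stable isomer.

The fallback uses known chemistry only and gives up the annulation: ring A is taken ready-made and O8 is introduced by nuclear oxidation. It sets out from isovaleryl chloride 6, the only numbered compound it keeps, together with santin F1 (5,7-dihydroxy-3,6,4'-trimethoxyflavone, available from phytochemical suppliers). It comes back to the route at target 16. Williamson benzylation (BnBr, K2CO3, acetone, reflux) should touch only the acidic 7-OH, because the 5-OH is tied up in the chelate with the C4 carbonyl, and should give 7-O-benzylsantin F2. Elbs persulfate oxidation (K2S2O8, aq. KOH, pyridine, rt) attacks the carbon para to the 5-phenoxide, C8, since the ortho carbon C6 is blocked. This should give the potassium 8-sulfate F3, which warm dilute HCl hydrolyses to 7-benzyloxy-5,8-dihydroxy-3,6,4'-trimethoxyflavone F4. One equivalent of 6 in pyridine at 0 °C should acylate the unchelated 8-OH and leave the chelated 5-OH, giving the 7-O-benzyl 8-isovalerate F5. Neutral hydrogenolysis (H2, Pd/C, EtOAc, rt) then removes the benzyl group and should give 16 without any base that could move the ester.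

Step 6. Three things may go wrong: decarboxylation of 10 under the HCl that is released, slow reaction of the insoluble diacid, and loss of HCl from 11 on concentration with oligomerisation of the resulting ketene. The fallback sets out from 10 and comes back at 11. The diacid is first persilylated (hexamethyldisilazane, CH2Cl2, reflux) to the soluble, distillable bis(trimethylsilyl) methoxymalonate F6. Oxalyl chloride with catalytic DMF in CH2Cl2 at 0 °C then converts the silyl ester into the acid chloride under neutral, homogeneous conditions. No HCl is formed and all by-products are volatile, so the solution of 11 can go into step 7 after brief evacuation.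

Step 3. Four things may go wrong: displacement of the vinylogous acyl iodide or opening of the pyranone by the hot aqueous base, protodeiodination, and protodeboronation of the electron-rich boronic acid. The fallback inverts the order of coupling and esterification and replaces the base-dependent coupling by a base-free one. It sets out from 3 and comes back at 7, so the step count does not change. Acylation of 3 with 6 (Et3N, DMAP cat., CH2Cl2, 0 °C to rt) should give (6-iodo-5-methoxy-4-oxo-4H-pyran-2-yl)methyl 3-methylbutanoate F7. Negishi coupling of this iodide with commercial 4-methoxyphenylzinc iodide (Pd(PPh3)4, THF, rt to 50 °C) tolerates the ester and the pyranone and should give 7 directly.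

Further compounds
F1 | step 7 | santin (5,7-dihydroxy-3,6,4'-trimethoxyflavone) | COc1ccc(-c2oc3cc(O)c(OC)c(O)c3c(=O)c2OC)cc1
F2 | step 7 | 7-O-benzylsantin (7-benzyloxy-5-hydroxy-3,6,4'-trimethoxyflavone) | COc1ccc(-c2oc3cc(OCc4ccccc4)c(OC)c(O)c3c(=O)c2OC)cc1
F3 | step 7 | potassium 7-benzyloxy-5-hydroxy-3,6,4'-trimethoxyflavon-8-yl sulfate | COc1ccc(-c2oc3c(OS(=O)(=O)[O-])c(OCc4ccccc4)c(OC)c(O)c3c(=O)c2OC)cc1.[K+]
F4 | step 7 | 7-benzyloxy-5,8-dihydroxy-3,6,4'-trimethoxyflavone | COc1ccc(-c2oc3c(O)c(OCc4ccccc4)c(OC)c(O)c3c(=O)c2OC)cc1
F5 | step 7 | 7-benzyloxy-5-hydroxy-3,6,4'-trimethoxyflavon-8-yl 3-methylbutanoate | COc1ccc(-c2oc3c(OC(=O)CC(C)C)c(OCc4ccccc4)c(OC)c(O)c3c(=O)c2OC)cc1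
F6 | step 6 | bis(trimethylsilyl) methoxymalonate | COC(C(=O)O[Si](C)(C)C)C(=O)O[Si](C)(C)C
F7 | step 3 | (6-iodo-5-methoxy-4-oxo-4H-pyran-2-yl)methyl 3-methylbutanoate | CC(C)CC(=O)OCc1cc(=O)c(OC)c(I)o1
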